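**Retrosynthetic overview**
- Target 19 is the tridepside A–B–C: A is 4-hydroxy-2,3-dimethoxy-6-methylbenzoyl, B is the central ring, C is the acid terminus. Rings B and C are both orsellinate rings (C1 bears the carboxyl carbon, then 2-OH, 4-O, 6-CH3), which is the pattern of a folded C8 tetraketide chain.
- Key disconnection: ring B is not brought in as an arene. The cut goes at once through the B–C depside bond (acyl carbon of B to 4-O of C) and the C1–C6 bond of ring B. This leads back to phenol 7 (ring C) and the acyclic diketo-dioxinone 5, which is two steps from 1.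
- Ring C is bought as orsellinic acid 6 and only capped as its benzyl ester 7, and ring A is bought as arene 11. Order of ring formation: ring B is the only ring the route closes, and it is closed on the 4-O of ring C.
- The key step delivers ring B with its 2-OH chelated and its 4-OH free, so the A–B ester needs no protecting group on B or C, whereas a second unit of 6 as ring B would need both phenols masked and freed again. Ring A acid 15 comes from 11 by deoxygenation, silylation and ortho-lithiation/carboxylation at the C–H between OMe and CH3.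
- Endgame: desilylation, then hydrogenolysis of the benzyl ester.

Key step: step 4

Remark: the target has no stereocentre, stereogenic axis or configured double bond, so it is achiral and the demand for a single enantiomer is met by the constitution alone.

**Step 1**
Reactants: 1 2,2,6-trimethyl-4H-1,3-dioxin-4-one
Product: 3 2,2-dimethyl-6-(2-oxopropyl)-4H-1,3-dioxin-4-one, via lithium dienolate 2 (not isolated)
Conditions: 1 (2 equiv), LiHMDS (2 equiv), THF, −78 °C; AcCl (1 equiv), −78 °C; cold 1 M HCl
Reagents that add atoms: acetyl chloride, CC(=O)Cl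
Why: Deprotonation of the 6-methyl group gives the extended dienolate, which is C-acylated at its γ-carbon (vinylogous Claisen-type acylation), while the second equivalent of dienolate absorbs the more acidic product and returns 1 for recovery.

**Step 2**
Reactants: 3 2,2-dimethyl-6-(2-oxopropyl)-4H-1,3-dioxin-4-one
Product: 5 6-(2,4-dioxopentyl)-2,2-dimethyl-4H-1,3-dioxin-4-one, via dilithio dianion 4 (not isolated)
Conditions: LDA (2.2 equiv), THF, −78 °C; MeC(O)N(OMe)Me, −78 to −30 °C; cold 1 M HCl
Reagents that add atoms: N-methoxy-N-methylacetamide, CC(=O)N(C)OC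
Why: In this crossed Claisen condensation of a β-dicarbonyl-type dianion the last-formed, most reactive terminal CH2 carbanion attacks the N-methoxy-N-methylamide, and the chelated tetrahedral adduct releases the 1,3-diketone only on the acidic quench, so neither over-addition nor proton exchange should interfere.

**Step 3**
Reactants: 6 2,4-dihydroxy-6-methylbenzoic acid (orsellinic acid)
Product: 7 benzyl 2,4-dihydroxy-6-methylbenzoate (benzyl orsellinate)
Conditions: BnBr (1.05 equiv), KHCO3 (1.1 equiv), DMF, rt
Reagents that add atoms: benzyl bromide, BrCc1ccccc1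
Why: In this SN2 O-alkylation of a carboxylate the weak base hydrogencarbonate deprotonates only the carboxylic acid and not the phenols, so benzylation should stop at the ester, and room temperature avoids decarboxylation of the electron-rich acid.

**Step 4**
Reactants: 5 6-(2,4-dioxopentyl)-2,2-dimethyl-4H-1,3-dioxin-4-one; 7 benzyl 2,4-dihydroxy-6-methylbenzoate
Product: 10 benzyl 4-[(2,4-dihydroxy-6-methylbenzoyl)oxy]-2-hydroxy-6-methylbenzoate (benzyl lecanorate), via acylketene 8 (not isolated), via aryl triketo ester 9 (not isolated)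
Conditions: 7 (2 equiv), PhMe, 110 °C, slow addition of 5; cool; Et3N (cat.), CH2Cl2, rt; 1 M HCl wash; excess 7 recovered
Reagents that add atoms: none
Why: At 110 °C dioxinone 5 loses acetone by a retro-hetero-Diels–Alder reaction, the ketene carbon of 8 is captured by the 4-OH of 7 to make the B–C depside C(=O)–O bond of 9, and triethylamine then starts the intramolecular aldol addition of C2 of the trioxooctanoyl chain to its C7 methyl ketone, after which loss of water and enolisation of C3 and C5 give aromatic ring B. The closest known reaction types are the resorcylate synthesis from diketo-dioxinones and alcohols (thermolysis, ketene capture, base-induced aldol aromatisation) and the acetoacetylation of phenols with the parent dioxinone 1, so only the nucleophile differs from close precedent. Ring B closes in a 6-exo-trig aldol mode that forms its C1–C6 bond, and aromatisation makes the closure irreversible. No stereocentre remains, since the transient carbinol carbon becomes C6 of the arene. The step needs capture at the 4-OH and not the 2-OH of 7, which the hydrogen bond of the 2-OH to the benzyl ester carbonyl and its flanked position secure, and it needs intermolecular capture to outrun lactonisation of 8 to a 4-hydroxy-2-pyrone, which slow addition of 5 to a hot concentrated solution of excess 7 secures. The new 4-OH of ring B appears only in the cold basic phase when no ketene is left, so a third unit is not added, and the mild amine base at room temperature favours the aldol path over expulsion of the phenoxide of 7.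

**Step 5**
Reactants: 11 3-hydroxy-4,5-dimethoxybenzaldehyde
Product: 12 2,3-dimethoxy-5-methylphenol
Conditions: H2 (3 bar), 10% Pd/C, AcOH, rt
Reagents that add atoms: none
Why: Catalytic hydrogenation of the electron-rich aldehyde to the benzylic alcohol, followed by acid-assisted benzylic hydrogenolysis that the para-methoxy group activates, should give the methyl group.

**Step 6**
Reactants: 12 2,3-dimethoxy-5-methylphenol
Product: 13 triisopropyl(2,3-dimethoxy-5-methylphenoxy)silane
Conditions: TIPSCl, imidazole, DMF, rt
Reagents that add atoms: triisopropylsilyl chloride, CC(C)[Si](Cl)(C(C)C)C(C)C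
Why: This is a standard phenol silylation, and the TIPS group is chosen because it survives butyllithium, does not coordinate lithium and shields the neighbouring C6–H.

**Step 7**
Reactants: 13 triisopropyl(2,3-dimethoxy-5-methylphenoxy)silane
Product: 15 2,3-dimethoxy-6-methyl-4-[(triisopropylsilyl)oxy]benzoic acid, via aryllithium 14 (not isolated)
Conditions: n-BuLi, TMEDA, Et2O, 0 °C to rt; CO2, −78 °C to rt; cold 1 M HCl
Reagents that add atoms: carbon dioxide, O=C=O
Why: In this directed ortho-metalation C4–H of 13 (between 3-OMe and 5-CH3) is the only ring C–H ortho to a coordinating methoxy group, whereas C6–H lies between the bulky non-coordinating OTIPS group and the methyl group, so the aryllithium should form at C4 and be carboxylated there.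

**Step 8**
Reactants: 15 2,3-dimethoxy-6-methyl-4-[(triisopropylsilyl)oxy]benzoic acid; 10 benzyl 4-[(2,4-dihydroxy-6-methylbenzoyl)oxy]-2-hydroxy-6-methylbenzoate
Product: 17 benzyl 4-{[4-({2,3-dimethoxy-6-methyl-4-[(triisopropylsilyl)oxy]benzoyl}oxy)-2-hydroxy-6-methylbenzoyl]oxy}-2-hydroxy-6-methylbenzoate, via mixed anhydride 16 (not isolated)
Conditions: (CF3CO)2O, PhMe, rt
Reagents that add atoms: none
Why: This is the classical depside condensation through the aroyl trifluoroacetate of an electron-rich 2,6-disubstituted benzoic acid, which acylates only the unchelated 4-OH of ring B because both 2-OH groups are hydrogen-bonded to their ester carbonyls.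

**Step 9**
Reactants: 17 the silyl-protected benzyl ester of the tridepside
Product: 18 benzyl 4-({4-[(4-hydroxy-2,3-dimethoxy-6-methylbenzoyl)oxy]-2-hydroxy-6-methylbenzoyl}oxy)-2-hydroxy-6-methylbenzoate
Conditions: TBAF, AcOH (1:1), THF, 0 °C
Reagents that add atoms: none
Why: Fluoride-induced cleavage of the aryl silyl ether is fast, and the acetic acid buffer protonates the phenoxide at once, so the two aryl ester bonds should not be attacked.

**Step 10**
Reactants: 18 benzyl 4-({4-[(4-hydroxy-2,3-dimethoxy-6-methylbenzoyl)oxy]-2-hydroxy-6-methylbenzoyl}oxy)-2-hydroxy-6-methylbenzoate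
Product: 19 4-({4-[(4-hydroxy-2,3-dimethoxy-6-methylbenzoyl)oxy]-2-hydroxy-6-methylbenzoyl}oxy)-2-hydroxy-6-methylbenzoic acid (target)
Conditions: H2 (1 atm), 10% Pd/C, EtOAc, rt
Reagents that add atoms: none
Why: Catalytic hydrogenolysis of the benzyl ester is neutral and non-nucleophilic, so it should free the acid of ring C without touching the depside bonds or the aryl methyl ethers.

**Compound list**
1 | 2,2,6-trimethyl-4H-1,3-dioxin-4-one | CC1=CC(=O)OC(C)(C)O1 | starting material
2 | lithium dienolate of 1 | C=C1C=C(O[Li])OC(C)(C)O1 | intermediate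
3 | 2,2-dimethyl-6-(2-oxopropyl)-4H-1,3-dioxin-4-one | CC(=O)CC1=CC(=O)OC(C)(C)O1 | intermediate
4 | dilithio dianion of 3 | C=C(O[Li])C=C1C=C(O[Li])OC(C)(C)O1 | intermediate
5 | 6-(2,4-dioxopentyl)-2,2-dimethyl-4H-1,3-dioxin-4-one | CC(=O)CC(=O)CC1=CC(=O)OC(C)(C)O1 | intermediate
6 | 2,4-dihydroxy-6-methylbenzoic acid (orsellinic acid) | Cc1cc(O)cc(O)c1C(=O)O | starting material
7 | benzyl 2,4-dihydroxy-6-methylbenzoate | Cc1cc(O)cc(O)c1C(=O)OCc1ccccc1 | intermediate
8 | 3,5,7-trioxooct-1-en-1-one (acylketene) | CC(=O)CC(=O)CC(=O)C=C=O | intermediate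
9 | benzyl 2-hydroxy-6-methyl-4-[(3,5,7-trioxooctanoyl)oxy]benzoate | CC(=O)CC(=O)CC(=O)CC(=O)Oc1cc(C)c(C(=O)OCc2ccccc2)c(O)c1 | intermediate
10 | benzyl 4-[(2,4-dihydroxy-6-methylbenzoyl)oxy]-2-hydroxy-6-methylbenzoate | Cc1cc(O)cc(O)c1C(=O)Oc1cc(C)c(C(=O)OCc2ccccc2)c(O)c1 | intermediate
11 | 3-hydroxy-4,5-dimethoxybenzaldehyde | COc1cc(C=O)cc(O)c1OC | starting material
12 | 2,3-dimethoxy-5-methylphenol | COc1cc(C)cc(O)c1OC | intermediate
13 | triisopropyl(2,3-dimethoxy-5-methylphenoxy)silane | COc1cc(C)cc(O[Si](C(C)C)(C(C)C)C(C)C)c1OC | intermediate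
14 | {2,3-dimethoxy-6-methyl-4-[(triisopropylsilyl)oxy]phenyl}lithium | COc1c([Li])c(C)cc(O[Si](C(C)C)(C(C)C)C(C)C)c1OC | intermediate
15 | 2,3-dimethoxy-6-methyl-4-[(triisopropylsilyl)oxy]benzoic acid | COc1c(O[Si](C(C)C)(C(C)C)C(C)C)cc(C)c(C(=O)O)c1OC | intermediate
16 | 2,3-dimethoxy-6-methyl-4-[(triisopropylsilyl)oxy]benzoic trifluoroacetic anhydride | COc1c(O[Si](C(C)C)(C(C)C)C(C)C)cc(C)c(C(=O)OC(=O)C(F)(F)F)c1OC | intermediate
17 | benzyl 4-{[4-({2,3-dimethoxy-6-methyl-4-[(triisopropylsilyl)oxy]benzoyl}oxy)-2-hydroxy-6-methylbenzoyl]oxy}-2-hydroxy-6-methylbenzoate | COc1c(O[Si](C(C)C)(C(C)C)C(C)C)cc(C)c(C(=O)Oc2cc(C)c(C(=O)Oc3cc(C)c(C(=O)OCc4ccccc4)c(O)c3)c(O)c2)c1OC | intermediate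
18 | benzyl 4-({4-[(4-hydroxy-2,3-dimethoxy-6-methylbenzoyl)oxy]-2-hydroxy-6-methylbenzoyl}oxy)-2-hydroxy-6-methylbenzoate | COc1c(O)cc(C)c(C(=O)Oc2cc(C)c(C(=O)Oc3cc(C)c(C(=O)OCc4ccccc4)c(O)c3)c(O)c2)c1OC | intermediate
19 | 4-({4-[(4-hydroxy-2,3-dimethoxy-6-methylbenzoyl)oxy]-2-hydroxy-6-methylbenzoyl}oxy)-2-hydroxy-6-methylbenzoic acid | COc1c(O)cc(C)c(C(=O)Oc2cc(C)c(C(=O)Oc3cc(C)c(C(=O)O)c(O)c3)c(O)c2)c1OC | target

Total step count: 10
Longest linear sequence: 6 (steps 1, 2, 4, 8, 9, 10; the ring A branch, steps 5, 6, 7, 8, 9, 10, is of equal length)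

**Steps most likely to fail**

1. **Step 4.** Capture of the ketene by the electron-poor phenol may be too slow, so that unimolecular lactonisation or dimerisation of the ketene consumes it. The phenoxide may also be expelled from the aryl triketo ester before the aldol closure.
   - The fallback makes the arene first and the ester second. It sets out from 7 and comes back at 10.
   - Compound 7 is treated with NaH and MOMCl in DMF to give benzyl 2,4-bis(methoxymethoxy)-6-methylbenzoate F1.
   - Hydrogenolysis (H2, Pd/C, EtOAc) gives 2,4-bis(methoxymethoxy)-6-methylbenzoic acid F2.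
   - Carbodiimide esterification (EDC, DMAP, CH2Cl2) with a second portion of 7 at its free 4-OH gives benzyl 4-{[2,4-bis(methoxymethoxy)-6-methylbenzoyl]oxy}-2-hydroxy-6-methylbenzoate F3.
   - HCl in THF/i-PrOH removes both acetals to give 10.

2. **Step 7.** Lithiation at the flanked ring position may be sluggish, and lateral deprotonation of the methyl group or silyl migration may then compete.
   - The fallback replaces C–H lithiation by a C–O to C–C exchange whose position is fixed by a quinone oxygen. It sets out from 12 and comes back at 15.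
   - Oxidation of 12 (O2, salcomine, DMF) gives 2,3-dimethoxy-5-methyl-1,4-benzoquinone F4, which is also an article of commerce.
   - Na2S2O4 reduces it to 2,3-dimethoxy-5-methylbenzene-1,4-diol F5.
   - TIPSCl/imidazole silylates the less hindered hydroxyl (next to C–H, not next to CH3) to give 2,3-dimethoxy-6-methyl-4-[(triisopropylsilyl)oxy]phenol F6.
   - Tf2O/pyridine gives 2,3-dimethoxy-6-methyl-4-[(triisopropylsilyl)oxy]phenyl trifluoromethanesulfonate F7.
   - Palladium-catalysed hydroxycarbonylation (Pd(OAc)2, dppf, CO, Et3N, DMF/H2O, 80 °C) gives 15.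

3. **Step 2.** Proton transfer within the dianion mixture, attack at the dioxinone carbonyl, or premature base-induced aromatisation of the sensitive product during quench and purification may erode the step.
   - The fallback avoids the dianion. It sets out from 1 (through dienolate 2) and comes back at 5.
   - Dienolate 2 is acylated with allyl 3-chloro-3-oxopropanoate to give allyl 4-(2,2-dimethyl-4-oxo-4H-1,3-dioxin-6-yl)-3-oxobutanoate F8.
   - Magnesium-mediated C-acetylation (MgCl2, pyridine, AcCl, CH2Cl2) gives allyl 2-acetyl-4-(2,2-dimethyl-4-oxo-4H-1,3-dioxin-6-yl)-3-oxobutanoate F9.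
   - Pd(PPh3)4 with morpholine brings about deallylation and decarboxylation under near-neutral conditions to give 5.

**Further compounds**
F1 | step 4 | benzyl 2,4-bis(methoxymethoxy)-6-methylbenzoate | COCOc1cc(C)c(C(=O)OCc2ccccc2)c(OCOC)c1
F2 | step 4 | 2,4-bis(methoxymethoxy)-6-methylbenzoic acid | COCOc1cc(C)c(C(=O)O)c(OCOC)c1
F3 | step 4 | benzyl 4-{[2,4-bis(methoxymethoxy)-6-methylbenzoyl]oxy}-2-hydroxy-6-methylbenzoate | COCOc1cc(C)c(C(=O)Oc2cc(C)c(C(=O)OCc3ccccc3)c(O)c2)c(OCOC)c1
F4 | step 7 | 2,3-dimethoxy-5-methyl-1,4-benzoquinone | COC1=C(OC)C(=O)C(C)=CC1=O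
F5 | step 7 | 2,3-dimethoxy-5-methylbenzene-1,4-diol | COc1c(O)cc(C)c(O)c1OC
F6 | step 7 | 2,3-dimethoxy-6-methyl-4-[(triisopropylsilyl)oxy]phenol | COc1c(O[Si](C(C)C)(C(C)C)C(C)C)cc(C)c(O)c1OC
F7 | step 7 | 2,3-dimethoxy-6-methyl-4-[(triisopropylsilyl)oxy]phenyl trifluoromethanesulfonate | COc1c(O[Si](C(C)C)(C(C)C)C(C)C)cc(C)c(OS(=O)(=O)C(F)(F)F)c1OC
F8 | step 2 | allyl 4-(2,2-dimethyl-4-oxo-4H-1,3-dioxin-6-yl)-3-oxobutanoate | C=CCOC(=O)CC(=O)CC1=CC(=O)OC(C)(C)O1
F9 | step 2 | allyl 2-acetyl-4-(2,2-dimethyl-4-oxo-4H-1,3-dioxin-6-yl)-3-oxobutanoate | C=CCOC(=O)C(C(C)=O)C(=O)CC1=CC(=O)OC(C)(C)O1
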